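I choose to treat Z in this flask as a lag chasing a slowly sinking target, and I keep two times.

| flask | X | Q | J | remark | time |
|---|---|---|---|---|---|
| Sunday's | 0.051 M | 0.051 M | 92 µM | run made earlier |  |
| Monday's | 0.051 M | 0.20 M | 92 µM | run made earlier |  |
| Wednesday's | 0.025 M | 0.102 M | 92 µM | run made earlier |  |
| flask | 0.051 M | 0.102 M | 92 µM |  | 40 h |

| run | time / h | Z / % | L / % |
|---|---|---|---|
| Sunday's | 0.417 | 8.2 | 0 |
| Sunday's | 1.00 | 8.7 | 0.9 |
| Sunday's | 2.00 | 9.9 | 0 |
| Sunday's | 5.00 | 10.2 | 0.3 |
| Sunday's | 10.0 | 9.7 | 0.9 |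
| Sunday's | 25.0 | 7.9 | 2.1 |
| Monday's | 0.417 | 8.4 | 0 |
| Monday's | 1.00 | 10.1 | 0.5 |
| Monday's | 2.00 | 10.0 | 0.6 |
| Monday's | 5.00 | 10.4 | 2.1 |
| Monday's | 10.0 | 9.6 | 4.3 |
| Monday's | 25.0 | 7.6 | 9.8 |
| Wednesday's | 0.417 | 7.1 | 0.8 |
| Wednesday's | 1.33 | 10.1 | 0 |
| Wednesday's | 3.00 | 10.6 | 0 |
| Wednesday's | 8.00 | 9.2 | 1.9 |
| Wednesday's | 25.0 | 8.3 | 6.1 |

(each reading ± 0.5 percentage points)

- percentages count the X that a species holds: one D counts as two
- reactions considered so far: Q + J + Z -> J + L; X + Z -> D; 2 J <-> E; X + J <-> J + Z

- time, not beyond 40 h, at which the flask holds most Z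
- the amount of Z, in percent of the X charged, at that time
- the first time at which Z reaches 5.1%, in the same percent

In Sunday's, Monday's and Wednesday's runs, whose Q and X differ, Z stands near 10.4% a few hours in, and averages 7.90% at the first reading. I read this as a fast pre-equilibrium. I take the gap to that level to close exponentially, and I call its e-folding time the settling time:

settling time = 0.293 h

In Sunday's and Monday's runs Z then sinks between 5.00 h and 25.0 h. Sunday and Monday share this flask's X and bracket its Q, so I average their slopes:

drain time = 70.3 h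

Because the drain time is far longer than the settling time, I expect this flask's peak close to the level read above. It comes when the gap, as a share of the target, has shrunk to settling time over drain time:

peak time = settling time × ln(drain time / settling time) = 1.60 h

With the same settling time I expect the level asked at 0.197 h.

The forecast gives 1.8 h, later than mine, with 10.3% and 0.2 h: “The peak comes when relaxation matches this drift”.

The flask gives 1.78 h, 10.2% and 0.225 h.

    Q + J + Z → J + L (k = 2.30 /M²/s)
    X + Z → D (k = 3.90 × 10⁻⁴ /M/s)
    2 J ⇌ E, settled at all times (K = 41000 /M)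
    X + J ⇌ J + Z (K = 0.120, k = 3.10 /M/s)

The neighbouring flask charges 3.7 × 10⁻⁴ M of J, and at 40.0 h holds 16.6% of it as J against 30.4% here, so it has 2.20 times the free J of this flask at that time. Dividing the settling time by that gives 0.133 h, and if I hold my drain time, the reckoning puts the neighbour's peak at 0.834 h. The neighbour's highest Z is 10.4%, and it ends with L at 15.4% against 7.43% here.

The readings were computed on assumed constants; the scatter is artificial.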